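**Plan**
1. Numbering used below: ring C1–C10 (C1=C2 alkene, C3 ketone, C4 bearing C15H2OH, C5H2, C6–O of the lactone, C7, C8–O-angeloyl, C9H2, C10(OH) bearing C14H3); lactone C11(=C13H2)–C12(=O)–O–C6.
2. Cuts: C1=C2 (ring-closing metathesis) and C2–C3 (vinyl addition); the C8 ester; C11=C13; then together the lactone O–C6 bond and C7–C11 (amide-acetal Claisen rearrangement, then iodolactonisation); C4–C5 (aldol); C6=C7 and C8–O (aminoxylation/olefination).
3. Forward: (R)-linalool gives the C7–C10 aldehyde and then the C5–C10 enal; the aldol adds C3/C4/C15; the lactone ring is closed first (step 11) and the ten-membered ring last (step 19).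
4. Feature that makes the key event possible: the lactone oxygen sits on C6, γ to C12 and next to the unsubstituted C5H2. A C12 carbonyl oxygen can therefore close the five-membered ring onto a C5=C6 alkene, which is exactly the alkene that a [3,3] shift from a C5 carbinol leaves behind when it makes C7–C11. The helper iodine on C5 is removed afterwards.
5. Stereochemistry: C10 from (R)-linalool; C8 from L-proline; C4 and the relay centre C5 from the Evans auxiliary; C7 by chirality transfer from C5; C6 by trans ring closure next to C7; Z-C1=C2 from ring strain; the Z ester from angelic acid.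

Key step: step 11

Remark: acid 10 is taken as a catalogue compound and commercial (R)-(−)-linalool is assumed to be of high enantiomeric purity. Compounds 33 and 34 are carried as C3-epimer mixtures because C3 becomes the ketone. Locants in names refer to the numbering of line 1.

**Step 1**
Reactants: 1 (R)-(−)-linalool
Product: 2 (R)-linalool triethylsilyl ether
Conditions: Et3SiOTf, 2,6-lutidine, CH2Cl2, −78 °C to 0 °C
Reagents that add atoms: triethylsilyl trifluoromethanesulfonate, CC[Si](CC)(CC)OS(=O)(=O)C(F)(F)F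
Why: Silylation of the tertiary alcohol with a silyl triflate keeps the later γ-hydroxy aldehyde from closing to a lactol; no stereocentre is touched.

**Step 2**
Reactants: 2 (R)-linalool triethylsilyl ether
Product: 4 (4R)-4-methyl-4-(triethylsilyloxy)hex-5-enal, via ozonide 3 (not isolated)
Conditions: O3 (1 equiv, Sudan Red 7B end point), CH2Cl2, −78 °C; then Me2S, −78 °C to rt
Reagents that add atoms: ozone, [O-][O+]=O
Why: Ozonolysis with reductive work-up; the electron-rich trisubstituted alkene should react far faster than the vinyl group next to the quaternary silyloxy carbon, and titration to the indicator end point stops the reaction there.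

**Step 3**
Reactants: 4 (4R)-4-methyl-4-(triethylsilyloxy)hex-5-enal
Product: 6 (2E,4R,6R)-N-methoxy-N,6-dimethyl-4-(phenylaminooxy)-6-(triethylsilyloxy)octa-2,7-dienamide, via aminoxy aldehyde 5 (not isolated)
Conditions: PhNO, L-proline (20 mol %), DMSO, rt; then (EtO)2P(O)CH2C(O)N(OMe)Me, LiCl, DBU, MeCN, 0 °C
Reagents that add atoms: nitrosobenzene, O=Nc1ccccc1; diethyl [2-(methoxy(methyl)amino)-2-oxoethyl]phosphonate, CCOP(=O)(CC(=O)N(C)OC)OCC
Why: Proline-catalysed α-aminoxylation (enamine catalysis) followed in the same flask by Horner–Wadsworth–Emmons olefination under Masamune–Roush conditions; L-proline should deliver the nitroso oxygen to the enamine face that gives the (R) C8–O centre, and the stabilised phosphonate gives the E alkene.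

**Step 4**
Reactants: 6 (2E,4R,6R)-N-methoxy-N,6-dimethyl-4-(phenylaminooxy)-6-(triethylsilyloxy)octa-2,7-dienamide
Product: 7 (2E,4R,6R)-4-hydroxy-N-methoxy-N,6-dimethyl-6-(triethylsilyloxy)octa-2,7-dienamide
Conditions: Cu(OAc)2 (30 mol %), EtOH, rt
Reagents that add atoms: none
Why: Copper-catalysed N–O bond cleavage of the O-alkyl-N-arylhydroxylamine (the nitrogen leaves as azobenzene) should free the C8 hydroxyl under neutral conditions without touching the enamide or either stereocentre.

**Step 5**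
Reactants: 7 (2E,4R,6R)-4-hydroxy-N-methoxy-N,6-dimethyl-6-(triethylsilyloxy)octa-2,7-dienamide
Product: 8 (2E,4R,6R)-4-(tert-butyldimethylsilyloxy)-N-methoxy-N,6-dimethyl-6-(triethylsilyloxy)octa-2,7-dienamide
Conditions: t-BuMe2SiCl, imidazole, DMF, rt
Reagents that add atoms: tert-butyldimethylsilyl chloride, CC(C)(C)[Si](C)(C)Cl
Why: Standard imidazole-mediated silylation of the secondary allylic alcohol; no stereocentre is touched.

**Step 6**
Reactants: 8 (2E,4R,6R)-4-(tert-butyldimethylsilyloxy)-N-methoxy-N,6-dimethyl-6-(triethylsilyloxy)octa-2,7-dienamide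
Product: 9 (2E,4R,6R)-4-(tert-butyldimethylsilyloxy)-6-methyl-6-(triethylsilyloxy)octa-2,7-dienal
Conditions: i-Bu2AlH, THF, −78 °C; aqueous potassium sodium tartrate
Reagents that add atoms: none
Why: Hydride reduction of the Weinreb amide should stop at the aldehyde because the chelated tetrahedral intermediate collapses only on work-up.

**Step 7**
Reactants: 10 3-[(4-methoxybenzyl)oxy]propanoic acid; 11 (S)-4-benzyl-2-oxazolidinone
Product: 13 (S)-4-benzyl-3-[3-(4-methoxybenzyloxy)propanoyl]oxazolidin-2-one, via mixed anhydride 12 (not isolated)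
Conditions: t-BuCOCl, Et3N, THF, −20 °C; then 11, LiCl, −20 °C to rt
Reagents that add atoms: none
Why: N-Acylation of the oxazolidinone through the mixed pivalic anhydride (LiCl/Et3N protocol).

**Step 8**
Reactants: 13 (S)-4-benzyl-3-[3-(4-methoxybenzyloxy)propanoyl]oxazolidin-2-one; 9 (2E,4R,6R)-4-(tert-butyldimethylsilyloxy)-6-methyl-6-(triethylsilyloxy)octa-2,7-dienal
Product: 15 syn-aldol adduct (4S,5R,6E,8R,10R; imide carbonyl = C15; C3H2–OPMB; C5–OH), via boron enolate 14 (not isolated)
Conditions: Bu2BOTf, i-Pr2NEt, CH2Cl2, −78 °C to 0 °C; then 9, −78 °C to −10 °C; pH 7 buffer, MeOH, H2O2, 0 °C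
Reagents that add atoms: none
Why: Evans syn-aldol reaction; the (Z)-boron enolate should react through a closed chair transition state on the face away from the benzyl group, which sets C4 (S) and the relay carbinol C5 (R), and a boron enolate at low temperature should not expel the β-alkoxy group.

**Step 9**
Reactants: 15 syn-aldol adduct
Product: 16 1,3-diol (C15H2OH and C5–OH free; 4S,5R,6E,8R,10R)
Conditions: LiBH4, MeOH (2 equiv), THF, 0 °C
Reagents that add atoms: none
Why: Reductive removal of the auxiliary turns the imide carbonyl into the C15 hydroxymethyl group; no enolate is formed, so C4 is not epimerised.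

**Step 10**
Reactants: 16 1,3-diol
Product: 17 allylic alcohol (C15–OTBDPS; C3–OPMB; C5–OH; 4R,5R,6E,8R,10R)
Conditions: t-BuPh2SiCl, imidazole, CH2Cl2, 0 °C
Reagents that add atoms: tert-butyldiphenylsilyl chloride, CC(C)(C)[Si](Cl)(c1ccccc1)c1ccccc1
Why: Selective silylation of the primary alcohol over the hindered secondary allylic alcohol leaves C5–OH free for the rearrangement.

**Step 11**
Reactants: 17 allylic alcohol
Product: 21 iodolactone (trans γ-lactone O–C6; C5–I; 4R,5R,6S,7S,8R,10R), via ketene N,O-acetal 18 (not isolated), via amide 19 (not isolated), via iminium lactone 20 (not isolated)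
Conditions: MeC(OMe)2NMe2, xylene, 140 °C (MeOH distilled off); concentrate; then I2, THF/H2O (2:1), rt, dark; aq Na2S2O3
Reagents that add atoms: N,N-dimethylacetamide dimethyl acetal, COC(C)(OC)N(C)C; iodine, [I][I]; water, O
Why: Exchange of the C5 hydroxyl into the amide acetal gives ketene N,O-acetal 18, whose [3,3] shift through a chair with the C4 substituent equatorial forms C7–C11 on the face that carried the oxygen, so the C5 (R) carbinol is spent to set C7 (S) and leaves the E C5=C6 alkene of amide 19. Iodine then activates this alkene and the amide oxygen attacks C6 in a 5-exo-trig closure anti to iodine, which forms the O–C6 bond and the γ-lactone ring; water hydrolyses iminium lactone 20 with loss of dimethylamine. The closest known reaction types are the Eschenmoser–Claisen rearrangement with 1,3-chirality transfer and the iodolactonisation of 3-substituted 4-alkenamides. C6 is controlled by the neighbouring C7 centre: closure to the iminium ion is reversible, so the ring should settle with the C5 and C8 chains trans, as in the target, while the iodide centre at C5 is temporary. The step needs the C5=C6 alkene to react in preference to the vinyl group and 5-exo in preference to 6-endo closure; only C5=C6 has an oxygen nucleophile within reach of a five-membered ring, and the released amine takes up the acid, so the tertiary allylic silyl ether should survive.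

**Step 12**
Reactants: 21 iodolactone
Product: 22 lactone (C5H2; 4R,6R,7S,8R,10R)
Conditions: Bu3SnH, AIBN (cat.), toluene, 80 °C
Reagents that add atoms: none
Why: Radical chain dehalogenation removes the helper iodine so that C5 becomes the ring CH2; hydrogen transfer from the tin hydride should outrun any cyclisation of the C5 radical onto the distant vinyl group.

**Step 13**
Reactants: 22 lactone
Product: 26 α-methylene lactone (4R,6R,7S,8R,10R), via lithium enolate 23 (not isolated), via Mannich base 24 (not isolated), via ammonium iodide 25 (not isolated)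
Conditions: LiN(i-Pr)2, THF, −78 °C; CH2=NMe2+ I−, −78 °C to rt; then MeI, MeOH, rt; then aq NaHCO3, CH2Cl2, rt
Reagents that add atoms: N,N-dimethylmethyleneiminium iodide (Eschenmoser's salt), C=[N+](C)C.[I-]
Why: α-Methylenation by Mannich reaction of the lactone enolate, quaternisation and E1cB elimination; the centre created at C11 is lost on elimination and C7 carries no acidic hydrogen.

**Step 14**
Reactants: 26 α-methylene lactone
Product: 27 diol (C8–OH and C10–OH free; 4R,6R,7R,8R,10R)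
Conditions: CSA (cat.), MeOH/CH2Cl2 (1:1), 0 °C to rt
Reagents that add atoms: none
Why: Acid-catalysed methanolysis removes the secondary TBS and tertiary TES ethers while the primary TBDPS ether and the PMB ether stay; the trans 6,12-lactone is the more stable of the two possible γ-lactones, so migration of the acyl group to O8 is not expected.

**Step 15**
Reactants: 27 diol; 28 angelic acid
Product: 30 C8 angelate (4R,6R,7S,8R,10R), via mixed anhydride 29 (not isolated)
Conditions: 28, 2,4,6-Cl3C6H2COCl, Et3N, toluene, rt; then 27, toluene, 80 °C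
Reagents that add atoms: none
Why: Yamaguchi-type esterification through the mixed anhydride, run without DMAP, is the established way to acylate with angelic acid without Z to E isomerisation; only the secondary C8 alcohol should react because the tertiary C10 alcohol is too hindered.

**Step 16**
Reactants: 30 C8 angelate
Product: 31 primary alcohol (C3H2OH; 4R,6R,7S,8R,10R)
Conditions: DDQ, CH2Cl2/pH 7 buffer (10:1), 0 °C
Reagents that add atoms: none
Why: Oxidative cleavage of the PMB ether by DDQ under buffered conditions leaves the esters, the lactone, the alkenes and the silyl ether untouched.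

**Step 17**
Reactants: 31 primary alcohol
Product: 32 aldehyde (C3HO; 4S,6R,7S,8R,10R)
Conditions: Dess–Martin periodinane, NaHCO3, CH2Cl2, 0 °C to rt
Reagents that add atoms: none
Why: Dess–Martin oxidation under buffered, non-basic conditions should give the α-branched aldehyde without epimerising C4 or eliminating the β-silyloxy group; the tertiary alcohol cannot be oxidised.

**Step 18**
Reactants: 32 aldehyde
Product: 33 vinyl carbinol (C3 epimers; 4S,6R,7S,8R,10R)
Conditions: CH2=CHBr, CrCl2, NiCl2 (cat.), DMSO/THF, rt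
Reagents that add atoms: vinyl bromide, C=CBr
Why: Nozaki–Hiyama–Kishi reaction; the vinylchromium reagent adds only to the aldehyde and tolerates the lactone, the acrylate-type alkene, the ester and the free tertiary alcohol, and the C3 epimer mixture is of no consequence.

**Step 19**
Reactants: 33 vinyl carbinol
Product: 34 ten-membered (1Z)-cycloalkene-3,10-diol (C3 epimers; C15–OTBDPS)
Conditions: second-generation Grubbs catalyst RuCl2(=CHPh)(H2IMes)(PCy3) (10 mol %), 1,4-benzoquinone (cat.), toluene (1 mM), 80 °C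
Reagents that add atoms: none
Why: Ring-closing metathesis at high dilution should join the two monosubstituted alkenes, since the 1,1-disubstituted acrylate alkene and the trisubstituted angelate alkene are poor metathesis partners; in a ten-membered ring the Z alkene is the less strained isomer, so reversible metathesis should deliver Z.

**Step 20**
Reactants: 34 ten-membered (1Z)-cycloalkene-3,10-diol
Product: 35 (1Z)-enone (C15–OTBDPS; 4S,6R,7S,8R,10R)
Conditions: Dess–Martin periodinane, NaHCO3, CH2Cl2, 0 °C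
Reagents that add atoms: none
Why: Dess–Martin oxidation converts both C3 epimers of the secondary allylic alcohol into the Z enone; the tertiary alcohol is inert and the buffered medium should avoid epimerisation at C4.

**Step 21**
Reactants: 35 (1Z)-enone
Product: 36 CNP0219400.1
Conditions: HF·pyridine, pyridine, THF, 0 °C to rt
Reagents that add atoms: none
Why: Fluoride-mediated desilylation with buffered HF·pyridine frees the C15 alcohol under conditions that should be too mild for retro-aldol cleavage or dehydration of the β-hydroxy ketone.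

**Compound list**
1 | (R)-(−)-linalool | C=C[C@](C)(O)CCC=C(C)C | starting material
2 | (R)-linalool triethylsilyl ether | C=C[C@](C)(O[Si](CC)(CC)CC)CCC=C(C)C | intermediate
3 | ozonide of 2 (1,2,4-trioxolane at the former trisubstituted alkene; not isolated) | C=C[C@](C)(O[Si](CC)(CC)CC)CCC1OOC(C)(C)O1 | intermediate
4 | (4R)-4-methyl-4-(triethylsilyloxy)hex-5-enal | C=C[C@](C)(O[Si](CC)(CC)CC)CCC=O | intermediate
5 | (2R,4R)-4-methyl-2-(phenylaminooxy)-4-(triethylsilyloxy)hex-5-enal (not isolated) | C=C[C@](C)(O[Si](CC)(CC)CC)C[C@@H](ONc1ccccc1)C=O | intermediate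
6 | (2E,4R,6R)-N-methoxy-N,6-dimethyl-4-(phenylaminooxy)-6-(triethylsilyloxy)octa-2,7-dienamide | C=C[C@](C)(O[Si](CC)(CC)CC)C[C@@H](ONc1ccccc1)/C=C/C(=O)N(C)OC | intermediate
7 | (2E,4R,6R)-4-hydroxy-N-methoxy-N,6-dimethyl-6-(triethylsilyloxy)octa-2,7-dienamide | C=C[C@](C)(O[Si](CC)(CC)CC)C[C@@H](O)/C=C/C(=O)N(C)OC | intermediate
8 | (2E,4R,6R)-4-(tert-butyldimethylsilyloxy)-N-methoxy-N,6-dimethyl-6-(triethylsilyloxy)octa-2,7-dienamide | C=C[C@](C)(O[Si](CC)(CC)CC)C[C@@H](O[Si](C)(C)C(C)(C)C)/C=C/C(=O)N(C)OC | intermediate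
9 | (2E,4R,6R)-4-(tert-butyldimethylsilyloxy)-6-methyl-6-(triethylsilyloxy)octa-2,7-dienal (C5–C10 enal) | C=C[C@](C)(O[Si](CC)(CC)CC)C[C@@H](O[Si](C)(C)C(C)(C)C)/C=C/C=O | intermediate
10 | 3-[(4-methoxybenzyl)oxy]propanoic acid | COc1ccc(COCCC(=O)O)cc1 | starting material
11 | (S)-4-benzyl-2-oxazolidinone | O=C1N[C@@H](Cc2ccccc2)CO1 | starting material
12 | mixed pivalic anhydride of 10 (not isolated) | COc1ccc(COCCC(=O)OC(=O)C(C)(C)C)cc1 | intermediate
13 | (S)-4-benzyl-3-[3-(4-methoxybenzyloxy)propanoyl]oxazolidin-2-one | COc1ccc(COCCC(=O)N2C(=O)OC[C@@H]2Cc3ccccc3)cc1 | intermediate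
14 | (Z)-dibutylboron enolate of 13 (not isolated) | CCCCB(CCCC)O/C(=C\COCc1ccc(OC)cc1)N2C(=O)OC[C@@H]2Cc3ccccc3 | intermediate
15 | syn-aldol adduct: N-acyl oxazolidinone, imide carbonyl = C15, C3H2–OPMB, C5–OH, E-C6=C7, C8–OTBS, C10–OTES (4S,5R,8R,10R) | O[C@H](/C=C/[C@H](O[Si](C)(C)C(C)(C)C)C[C@@](C)(O[Si](CC)(CC)CC)C=C)[C@@H](C(=O)N1C(=O)OC[C@@H]1Cc2ccccc2)COCc3ccc(OC)cc3 | intermediate
16 | 1,3-diol: C15H2OH, C5–OH, C3H2–OPMB (4S,5R,6E,8R,10R) | O[C@H](/C=C/[C@H](O[Si](C)(C)C(C)(C)C)C[C@@](C)(O[Si](CC)(CC)CC)C=C)[C@@H](CO)COCc1ccc(OC)cc1 | intermediate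
17 | allylic alcohol: C15–OTBDPS, C3–OPMB, C5–OH (4R,5R,6E,8R,10R) | O[C@H](/C=C/[C@H](O[Si](C)(C)C(C)(C)C)C[C@@](C)(O[Si](CC)(CC)CC)C=C)[C@@H](CO[Si](c1ccccc1)(c2ccccc2)C(C)(C)C)COCc3ccc(OC)cc3 | intermediate
18 | ketene N,O-acetal of 17 at O5 (not isolated) | C=C(N(C)C)O[C@H](/C=C/[C@H](O[Si](C)(C)C(C)(C)C)C[C@@](C)(O[Si](CC)(CC)CC)C=C)[C@@H](CO[Si](c1ccccc1)(c2ccccc2)C(C)(C)C)COCc3ccc(OC)cc3 | intermediate
19 | γ,δ-unsaturated N,N-dimethylamide: Me2N–C12(=O)–C11H2–C7, E-C5=C6 (4R,7S,8R,10R; not isolated) | CN(C)C(=O)C[C@@H](/C=C/[C@@H](CO[Si](c1ccccc1)(c2ccccc2)C(C)(C)C)COCc3ccc(OC)cc3)[C@H](O[Si](C)(C)C(C)(C)C)C[C@@](C)(O[Si](CC)(CC)CC)C=C | intermediate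
20 | iminium lactone iodide: 2-(dimethyliminio)tetrahydrofuran closed at O–C6, C5–I (not isolated) | C1C(=[N+](C)C)O[C@H]([C@H](I)[C@@H](CO[Si](c2ccccc2)(c3ccccc3)C(C)(C)C)COCc4ccc(OC)cc4)[C@H]1[C@H](O[Si](C)(C)C(C)(C)C)C[C@@](C)(O[Si](CC)(CC)CC)C=C.[I-] | intermediate
21 | iodolactone: trans γ-lactone (O–C6), C5–I (4R,5R,6S,7S,8R,10R) | C1C(=O)O[C@H]([C@H](I)[C@@H](CO[Si](c2ccccc2)(c3ccccc3)C(C)(C)C)COCc4ccc(OC)cc4)[C@H]1[C@H](O[Si](C)(C)C(C)(C)C)C[C@@](C)(O[Si](CC)(CC)CC)C=C | intermediate
22 | lactone with C5H2 (4R,6R,7S,8R,10R) | C1C(=O)O[C@H](C[C@@H](CO[Si](c2ccccc2)(c3ccccc3)C(C)(C)C)COCc4ccc(OC)cc4)[C@H]1[C@H](O[Si](C)(C)C(C)(C)C)C[C@@](C)(O[Si](CC)(CC)CC)C=C | intermediate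
23 | lithium enolate of 22 (not isolated) | C1=C([O-])O[C@H](C[C@@H](CO[Si](c2ccccc2)(c3ccccc3)C(C)(C)C)COCc4ccc(OC)cc4)[C@H]1[C@H](O[Si](C)(C)C(C)(C)C)C[C@@](C)(O[Si](CC)(CC)CC)C=C.[Li+] | intermediate
24 | Mannich base: C11–CH2NMe2 (C11 epimers; not isolated) | CN(C)CC1C(=O)O[C@H](C[C@@H](CO[Si](c2ccccc2)(c3ccccc3)C(C)(C)C)COCc4ccc(OC)cc4)[C@H]1[C@H](O[Si](C)(C)C(C)(C)C)C[C@@](C)(O[Si](CC)(CC)CC)C=C | intermediate
25 | trimethylammonium iodide of 24 (not isolated) | C[N+](C)(C)CC1C(=O)O[C@H](C[C@@H](CO[Si](c2ccccc2)(c3ccccc3)C(C)(C)C)COCc4ccc(OC)cc4)[C@H]1[C@H](O[Si](C)(C)C(C)(C)C)C[C@@](C)(O[Si](CC)(CC)CC)C=C.[I-] | intermediate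
26 | α-methylene lactone: C8–OTBS, C10–OTES, C15–OTBDPS, C3–OPMB (4R,6R,7S,8R,10R) | C=C1C(=O)O[C@H](C[C@@H](CO[Si](c2ccccc2)(c3ccccc3)C(C)(C)C)COCc4ccc(OC)cc4)[C@H]1[C@H](O[Si](C)(C)C(C)(C)C)C[C@@](C)(O[Si](CC)(CC)CC)C=C | intermediate
27 | diol: C8–OH and C10–OH free (4R,6R,7R,8R,10R) | C=C1C(=O)O[C@H](C[C@@H](CO[Si](c2ccccc2)(c3ccccc3)C(C)(C)C)COCc4ccc(OC)cc4)[C@H]1[C@H](O)C[C@@](C)(O)C=C | intermediate
28 | angelic acid, (Z)-2-methylbut-2-enoic acid | C/C=C(/C)C(=O)O | starting material
29 | angelic 2,4,6-trichlorobenzoic anhydride (not isolated) | C/C=C(/C)C(=O)OC(=O)c1c(Cl)cc(Cl)cc1Cl | intermediate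
30 | C8 angelate (4R,6R,7S,8R,10R) | C=C1C(=O)O[C@H](C[C@@H](CO[Si](c2ccccc2)(c3ccccc3)C(C)(C)C)COCc4ccc(OC)cc4)[C@H]1[C@H](OC(=O)/C(C)=C\C)C[C@@](C)(O)C=C | intermediate
31 | primary alcohol at C3 (4R,6R,7S,8R,10R) | C=C1C(=O)O[C@H](C[C@@H](CO[Si](c2ccccc2)(c3ccccc3)C(C)(C)C)CO)[C@H]1[C@H](OC(=O)/C(C)=C\C)C[C@@](C)(O)C=C | intermediate
32 | aldehyde at C3 (4S,6R,7S,8R,10R) | C=C1C(=O)O[C@H](C[C@@H](CO[Si](c2ccccc2)(c3ccccc3)C(C)(C)C)C=O)[C@H]1[C@H](OC(=O)/C(C)=C\C)C[C@@](C)(O)C=C | intermediate
33 | vinyl carbinol at C3 (C3 epimers; 4S,6R,7S,8R,10R) | C=C1C(=O)O[C@H](C[C@@H](CO[Si](c2ccccc2)(c3ccccc3)C(C)(C)C)C(O)C=C)[C@H]1[C@H](OC(=O)/C(C)=C\C)C[C@@](C)(O)C=C | intermediate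
34 | ten-membered (1Z)-cycloalkene-3,10-diol, C15–OTBDPS (C3 epimers; 4S,6R,7S,8R,10R) | C=C1C(=O)O[C@@H]2C[C@@H](CO[Si](c3ccccc3)(c4ccccc4)C(C)(C)C)C(O)/C=C\[C@](C)(O)C[C@@H](OC(=O)/C(C)=C\C)[C@@H]12 | intermediate
35 | (1Z)-enone, C15–OTBDPS (4S,6R,7S,8R,10R) | C=C1C(=O)O[C@@H]2C[C@@H](CO[Si](c3ccccc3)(c4ccccc4)C(C)(C)C)C(=O)/C=C\[C@](C)(O)C[C@@H](OC(=O)/C(C)=C\C)[C@@H]12 | intermediate
36 | CNP0219400.1 (4S,6R,7S,8R,10R; 1Z; angelate) | C=C1C(=O)O[C@@H]2C[C@@H](CO)C(=O)/C=C\[C@](C)(O)C[C@@H](OC(=O)/C(C)=C\C)[C@@H]12 | target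

**Step count**
Total: 21 steps. Longest linear sequence: 20 steps (steps 1–6 and 8–21, from (R)-linalool); step 7 is a one-step side branch.

**Steps most likely to fail**

1. Step 19. Ring closure to the strained ten-membered ring may lose to intermolecular metathesis, the catalyst may engage the exocyclic methylene, or the E cycloalkene may form under kinetic control. The fallback fixes the alkene geometry before ring closure and closes the C2–C3 bond instead. Setting out from 30, the vinyl group, the only electron-rich alkene, would be cleaved (OsO4 cat., NaIO4, 2,6-lutidine, dioxane/H2O) to the α-hydroxy aldehyde F1. Stork–Zhao olefination (Ph3P+CH2I I−, NaN(SiMe3)2, THF/DMPU, −78 °C) would give the (Z)-iodoalkene F2. DDQ and then Dess–Martin periodinane, as in steps 16 and 17, would give the alcohol F3 and the iodo aldehyde F4. An intramolecular Nozaki–Hiyama–Kishi reaction (CrCl2, NiCl2 cat., DMSO, high dilution) would then return to 34.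

2. Step 11. The iminium lactone may hydrolyse before it equilibrates, which would give poor trans selectivity at C6, or some 6-endo closure may occur. The fallback sets C6 by a reagent-controlled, stereospecific sequence. Setting out from amide 19, isolated after the rearrangement stage, Shi epoxidation (D-fructose-derived ketone, KHSO5, K2CO3, MeCN/dimethoxymethane/buffer, 0 °C) should give the (5R,6R)-epoxy amide F5. Acid (CSA cat., CH2Cl2, then water) would let the amide oxygen open the epoxide at C6 with inversion and hydrolyse to the C5-hydroxy lactone F6. Thiocarbonyldiimidazole would give the imidazolyl thiocarbamate F7, and Barton–McCombie reduction (Bu3SnH, AIBN, toluene, 80 °C) would return to 22.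

3. Step 15. The angeloyl group may isomerise to the E (tigloyl) isomer during activation, or the hindered C8 alcohol may acylate slowly. The fallback builds the Z alkene on the ester. Setting out from 27, carbodiimide coupling (DCC, DMAP, CH2Cl2) with 2-[bis(2,2,2-trifluoroethoxy)phosphoryl]propanoic acid would give the phosphonate ester F8. Still–Gennari olefination with acetaldehyde (KN(SiMe3)2, 18-crown-6, THF, −78 °C) would return to 30.

**Further compounds**
F1 | step 19 | α-hydroxy aldehyde at C1 (vinyl group of 30 cleaved) | C=C1C(=O)O[C@H](C[C@@H](CO[Si](c2ccccc2)(c3ccccc3)C(C)(C)C)COCc4ccc(OC)cc4)[C@H]1[C@H](OC(=O)/C(C)=C\C)C[C@@](C)(O)C=O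
F2 | step 19 | (Z)-iodoalkene at C1=C2 | C=C1C(=O)O[C@H](C[C@@H](CO[Si](c2ccccc2)(c3ccccc3)C(C)(C)C)COCc4ccc(OC)cc4)[C@H]1[C@H](OC(=O)/C(C)=C\C)C[C@@](C)(O)/C=C\I
F3 | step 19 | C3 primary alcohol with (Z)-iodoalkene | C=C1C(=O)O[C@H](C[C@@H](CO[Si](c2ccccc2)(c3ccccc3)C(C)(C)C)CO)[C@H]1[C@H](OC(=O)/C(C)=C\C)C[C@@](C)(O)/C=C\I
F4 | step 19 | C3 aldehyde with (Z)-iodoalkene | C=C1C(=O)O[C@H](C[C@@H](CO[Si](c2ccccc2)(c3ccccc3)C(C)(C)C)C=O)[C@H]1[C@H](OC(=O)/C(C)=C\C)C[C@@](C)(O)/C=C\I
F5 | step 11 | (5R,6R)-epoxy amide | CN(C)C(=O)C[C@@H]([C@H]1O[C@@H]1[C@@H](CO[Si](c2ccccc2)(c3ccccc3)C(C)(C)C)COCc4ccc(OC)cc4)[C@H](O[Si](C)(C)C(C)(C)C)C[C@@](C)(O[Si](CC)(CC)CC)C=C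
F6 | step 11 | C5-hydroxy trans-lactone | C1C(=O)O[C@H]([C@H](O)[C@@H](CO[Si](c2ccccc2)(c3ccccc3)C(C)(C)C)COCc4ccc(OC)cc4)[C@H]1[C@H](O[Si](C)(C)C(C)(C)C)C[C@@](C)(O[Si](CC)(CC)CC)C=C
F7 | step 11 | C5 O-(imidazol-1-ylthiocarbonyl) derivative of F6 | C1C(=O)O[C@H]([C@H](OC(=S)n2ccnc2)[C@@H](CO[Si](c3ccccc3)(c4ccccc4)C(C)(C)C)COCc5ccc(OC)cc5)[C@H]1[C@H](O[Si](C)(C)C(C)(C)C)C[C@@](C)(O[Si](CC)(CC)CC)C=C
F8 | step 15 | C8 2-[bis(2,2,2-trifluoroethoxy)phosphoryl]propanoate of 27 | C=C1C(=O)O[C@H](C[C@@H](CO[Si](c2ccccc2)(c3ccccc3)C(C)(C)C)COCc4ccc(OC)cc4)[C@H]1[C@H](OC(=O)C(C)P(=O)(OCC(F)(F)F)OCC(F)(F)F)C[C@@](C)(O)C=C
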